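**Assumptions:** (i) the (R)-diol in Step 1 is assumed to give the (R)-adduct; if the sense is opposite, the (S)-diol is used. (ii) 2,4-Dihydroxy-6-methylbenzaldehyde is taken as commercial; otherwise it comes from orcinol by one Vilsmeier formylation.

## Retrosynthetic overview
1. The target comes from one final hydrogenation/hydrogenolysis of 14, which removes two OBn groups and saturates the C=C.
2. The diarylmethane (ring B–CH2–ring C) is made by Suzuki coupling of the chiral ring-C aryl-Bpin 6 with the ring-B benzylic bromide 13.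
3. The only stereocentre, the tertiary benzylic carbinol, is set in the first step. A BINOL-type diol catalyses allylboration of commercial 2′-hydroxy-4′-bromoacetophenone (1). Cross-metathesis with 3-methylbut-1-ene then completes the 6-carbon chain, which is saturated at the end.
4. Ring B/A diaryl ether: regioselective 4-O-arylation of orcinol aldehyde (9) with the benzyl-protected aryl bromide 8, then protection, reduction and bromination.
5. No new rings are formed; the order of assembly is stereocentre → A–O–B ether → B–CH2–C link.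

## Route

**Step 1**
Reactants: 1 (1-(4-bromo-2-hydroxyphenyl)ethan-1-one); 2 (allyldiisopropoxyborane)
Product: 3, (2R)-2-(4-bromo-2-hydroxyphenyl)pent-4-en-2-ol
Conditions: 2 (2.5 equiv), (R)-3,3′-Br2-BINOL (20 mol%), iPrOH (2.5 equiv), PhMe, 0 °C → rt, 24 h; pH 7 buffer work-up
Reagents that add atoms: allyldiisopropoxyborane, C=CCB(OC(C)C)OC(C)C (adds allyl)
Why: Proposed new method: the free phenol exchanges onto boron so that the chelated aryloxy(allyl)borinate delivers allyl through a chair Zimmerman–Traxler-type TS, while BINOL exchanged onto boron in place of OiPr makes the boron centre chiral and selects the ketone face. The closest known reaction is diol-catalysed allylboration of ketones, here applied to a free 2-hydroxyaryl methyl ketone, where the phenol acts as a boron tether. This sets the (R) tertiary carbinol (OH > aryl > CH2 > CH3).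

**Step 2**
Reactants: 3; 4 (3-methylbut-1-ene)
Product: 5, (2R,4E)-2-(4-bromo-2-hydroxyphenyl)-6-methylhept-4-en-2-ol
Conditions: 4 (10 equiv), Hoveyda–Grubbs II (5 mol%), CH2Cl2, sealed tube, 40 °C, 16 h
Reagents that add atoms: 3-methylbut-1-ene, C=CC(C)C (adds =CH–CH(CH3)2; ethylene is lost)
Why: Olefin cross-metathesis of the terminal alkene gives the internal alkene, which after hydrogenation is the 4-methylpentyl chain. The stereocentre is untouched and ArBr, the phenol and the tertiary alcohol are inert to Ru.

**Step 3**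
Reactants: 5
Product: 6, (2R,4E)-2-[2-hydroxy-4-(4,4,5,5-tetramethyl-1,3,2-dioxaborolan-2-yl)phenyl]-6-methylhept-4-en-2-ol
Conditions: B2pin2 (1.3 equiv), PdCl2(dppf) (5 mol%), KOAc (3 equiv), dioxane, 80 °C, 12 h
Reagents that add atoms: B2pin2, CC1(C)OB(OC1(C)C)B1OC(C)(C)C(C)(C)O1 (adds Bpin)
Why: Miyaura borylation with a weak base tolerates the free OH groups and the alkene, and it is not acidic, so the o-hydroxybenzylic tertiary alcohol keeps its configuration.

**Step 4**
Reactants: 7 (3-bromo-5-methylphenol)
Product: 8, 1-(benzyloxy)-3-bromo-5-methylbenzene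
Conditions: BnBr (1.1 equiv), K2CO3, acetone, reflux, 8 h
Reagents that add atoms: benzyl bromide, BrCc1ccccc1 (adds Bn)
Why: Williamson O-benzylation of the phenol.

**Step 5**
Reactants: 8; 9 (2,4-dihydroxy-6-methylbenzaldehyde)
Product: 10, 4-[3-(benzyloxy)-5-methylphenoxy]-2-hydroxy-6-methylbenzaldehyde
Conditions: 8 (1.2 equiv), CuI (10 mol%), N,N-dimethylglycine (30 mol%), Cs2CO3 (2.5 equiv), dioxane, 105 °C, 24 h
Reagents that add atoms: none
Why: Ullmann–Ma diaryl ether synthesis occurs selectively at the more acidic, unhindered 4-OH; the 2-OH is locked by an H-bond to the CHO.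

**Step 6**
Reactants: 10
Product: 11, 2-(benzyloxy)-4-[3-(benzyloxy)-5-methylphenoxy]-6-methylbenzaldehyde
Conditions: BnBr (1.2 equiv), K2CO3, DMF, 60 °C, 6 h
Reagents that add atoms: benzyl bromide, BrCc1ccccc1 (adds Bn)
Why: O-benzylation of the chelated phenol blocks it, so no o-quinone methide can form later.

**Step 7**
Reactants: 11
Product: 12, [2-(benzyloxy)-4-(3-(benzyloxy)-5-methylphenoxy)-6-methylphenyl]methanol
Conditions: NaBH4 (1.5 equiv), THF/MeOH, 0 °C, 1 h
Reagents that add atoms: none (hydride only)
Why: Chemoselective aldehyde reduction; the ethers are inert.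

**Step 8**
Reactants: 12
Product: 13, 2-(benzyloxy)-1-(bromomethyl)-4-[3-(benzyloxy)-5-methylphenoxy]-6-methylbenzene
Conditions: CBr4 (1.3 equiv), PPh3 (1.3 equiv), CH2Cl2, 0 °C, 1 h; used crude
Reagents that add atoms: carbon tetrabromide, BrC(Br)(Br)Br (adds Br)
Why: Appel bromination under neutral conditions avoids acid-promoted side reactions of the electron-rich benzylic system.

**Step 9**
Reactants: 6; 13
Product: 14, 5-{[2-(benzyloxy)-4-(3-(benzyloxy)-5-methylphenoxy)-6-methylphenyl]methyl}-2-[(2R,4E)-2-hydroxy-6-methylhept-4-en-2-yl]phenol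
Conditions: PdCl2(dppf)·CH2Cl2 (5 mol%), K3PO4 (3 equiv), THF/H2O 10:1, 60 °C, 12 h
Reagents that add atoms: none
Why: Benzyl–aryl Suzuki–Miyaura coupling forms the diarylmethane under mild base, so the stereocentre is not ionised or racemised.

**Step 10**
Reactants: 14
Product: 15, target
Conditions: H2 (1 atm), 10% Pd/C, NaHCO3 (solid), EtOAc/EtOH, rt, 16 h
Reagents that add atoms: none (H2 adds hydrogen only)
Why: One hydrogenation removes both benzyl ethers and reduces the C=C to the saturated 4-methylpentyl chain. The neutral, buffered conditions leave the tertiary o-hydroxybenzylic C–O bond and the (R) centre intact.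

## Compound list
1 | 1-(4-bromo-2-hydroxyphenyl)ethanone | CC(=O)c1ccc(Br)cc1O | starting material
2 | allyldiisopropoxyborane | C=CCB(OC(C)C)OC(C)C | starting material
3 | (2R)-2-(4-bromo-2-hydroxyphenyl)pent-4-en-2-ol | Oc1cc(Br)ccc1[C@](C)(O)CC=C | intermediate
4 | 3-methylbut-1-ene | C=CC(C)C | starting material
5 | (2R,4E)-2-(4-bromo-2-hydroxyphenyl)-6-methylhept-4-en-2-ol | Oc1cc(Br)ccc1[C@](C)(O)C/C=C/C(C)C | intermediate
6 | aryl-Bpin of 5 | Oc1cc(B2OC(C)(C)C(C)(C)O2)ccc1[C@](C)(O)C/C=C/C(C)C | intermediate
7 | 3-bromo-5-methylphenol | Cc1cc(O)cc(Br)c1 | starting material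
8 | 1-(benzyloxy)-3-bromo-5-methylbenzene | Cc1cc(Br)cc(OCc2ccccc2)c1 | intermediate
9 | 2,4-dihydroxy-6-methylbenzaldehyde | Cc1cc(O)cc(O)c1C=O | starting material
10 | 4-[3-(benzyloxy)-5-methylphenoxy]-2-hydroxy-6-methylbenzaldehyde | Cc1cc(Oc2cc(C)cc(OCc3ccccc3)c2)cc(O)c1C=O | intermediate
11 | 2-(benzyloxy)-4-[3-(benzyloxy)-5-methylphenoxy]-6-methylbenzaldehyde | Cc1cc(Oc2cc(C)cc(OCc3ccccc3)c2)cc(OCc3ccccc3)c1C=O | intermediate
12 | benzylic alcohol from 11 | Cc1cc(Oc2cc(C)cc(OCc3ccccc3)c2)cc(OCc3ccccc3)c1CO | intermediate
13 | benzylic bromide from 12 | Cc1cc(Oc2cc(C)cc(OCc3ccccc3)c2)cc(OCc3ccccc3)c1CBr | intermediate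
14 | dibenzyl-protected alkene (Suzuki product) | Oc1cc(Cc2c(OCc3ccccc3)cc(Oc4cc(C)cc(OCc5ccccc5)c4)cc2C)ccc1[C@](C)(O)C/C=C/C(C)C | intermediate
15 | target, (R)-configured tertiary alcohol | Cc1cc(O)cc(Oc2cc(C)c(Cc3ccc([C@](C)(O)CCCC(C)C)c(O)c3)c(O)c2)c1 | target

## Counts
Total steps: 10. Longest linear sequence: 7 (7 → 8 → 10 → 11 → 12 → 13 → 14 → 15, i.e. Steps 4–10).

## Three steps most likely to fail
1. **Step 1 (proposed new step).** The phenol-tethered allylboration may give low ee, or be slow because the H-bonded ketone is poorly electrophilic and the phenol consumes boron.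
 Fallback: benzylate the phenol, run the known diol-catalysed allylboration on the 2-OBn ketone, and remove the extra Bn in Step 10. If ee is still low, use racemic allylMgBr addition and resolve by preparative chiral-phase HPLC.
2. **Step 9.** The hindered 2,6-disubstituted benzylic bromide may couple poorly, or the free phenol may be benzylated or the homoallylic alcohol undergo Pd β-carbon elimination.
 Fallback: metal-free Barluenga coupling of the N-tosylhydrazone of aldehyde 11 with the boronic acid from 6 (K2CO3, dioxane, 110 °C), which avoids the benzylic halide and Pd.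
3. **Step 5.** The Ullmann coupling of an electron-rich aryl bromide with a hindered phenol may be low-yielding or poorly regioselective.
 Fallback: Chan–Lam O-arylation of 9 with 3-(benzyloxy)-5-methylphenylboronic acid (made from 8 by BuLi then B(OMe)3), using Cu(OAc)2, pyridine, air.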